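## Analysis of the target

The target 30 is a 22-membered meta,para-cyclophane, labelled here as follows: chain carbons C1 (carbinol) to C14, ring A carbons C15 (bearing C14) to C20, ring B carbons C21 (bearing C1) to C26; the macrocycle runs through the ether oxygen, C19, C20, C15, C14 to C1 and C21 to C24. Ring A is a 1,3,5-trisubstituted benzene with a free hydroxyl at C17, the diaryl ether oxygen at C19, the chain end at C15 and hydrogen at C16, C18 and C20, whereas ring B is 3,4,5-trioxygenated, with hydroxyls at C23 and C25 flanking the ether oxygen at C24. The chain C1–C14 holds a (Z)-alkene at C8=C9. The only stereocenter is C1, a secondary benzylic carbinol of (R) configuration (OH > aryl > CH2 > H); it has no stereochemical partner and must be set by a catalyst. Sensitive groups are four electron-rich phenols, a benzylic alcohol para to an aryloxy group (ionisable under acid) and the Z-alkene, which rules out late hydrogenolysis and strong acid. The synthesis is hard for four reasons: the ether oxygen sits between two ortho oxygens on ring B and joins two electron-rich rings, which is the worst case for C–O coupling; ring A is a resorcinol whose two oxygens must be told apart; a 22-membered ring must be closed; and Z geometry in an unstrained large ring cannot be left to thermodynamics. The feature that invites the chosen move is ring A itself: the pattern C17–OH, C19–OAr, C15–alkyl with hydrogens in between is exactly what a vinylketene/alkynyl ether benzannulation writes onto a newly formed benzene ring.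

## Retrosynthetic reasoning

**30 from 28.** Only the acetal O–C bonds of three methoxymethyl ethers (on the oxygens of C1, C23 and C25) are cut. These oxygens must survive organolithium and Grignard reagents and 100 °C, and must be freed without protic acid (C1–O ionisation) and without hydrogen (alkene). One acetal type on all three oxygens allows a single non-protic cleavage. The C17 hydroxyl needs no protection because it is created in the key step.

**28 from 23 (key disconnection).** Ring A is taken apart at C17–C18 and C19–C20, and the same cut opens the macrocycle at C19–C20. This leaves a four-carbon unit C20–C15–C16–C17 (a cyclobutenone carrying the chain at C15) and a two-carbon unit C18–C19 (an alkynyl ether whose C19 carbon is already bonded to the C24 oxygen). The cut is made here because it removes every aryl C–O coupling, differentiates the two oxygens of ring A by construction (C17–OH from the ketene carbonyl, C19–O as the ether), and merges arene construction with macrocyclisation in one reagent-free thermal step. The precursor 23 is an open chain with one aromatic ring. The forward reaction has to capture the vinylketene by the tethered ynol ether in preference to a second molecule.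

**23 from 22, and 22 from 18 and 19.** The C14–C15 bond is cut: Grignard reagent 20, made from the terminal chloride of 18, adds to the vinylogous ester 19, and acid collapse transposes the carbonyl to give the 3-alkylcyclobutenone. A Grignard reagent and a terminal alkyne cannot coexist, so the alkyne C–H is masked as C–Si in 18 and 22 and unmasked in 23.

**18 from 16, and 16 from 15 and 14.** The O–C≡C unit comes from the dichlorovinyl ether of 16 by loss of two chlorines. This places the hindered C24–O–C bond formation at the phenol stage, where a small linear electrophile is used. The C1 oxygen is masked in 16. The C1–H bond of 15 is made from ketone 14 by asymmetric transfer hydrogenation, which has to distinguish aryl from n-alkyl.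

**14 from 12 and 13.** The C1–C2 bond is cut as an acyl substitution of Weinreb amide 12 by Grignard reagent 13. Reagent 13 is made from the bromide end of 5, so the chloride end remains as the later handle for C14.

**12 from 10 and 11; 10 back to 6.** Ring B comes from methyl gallate 6. Its central hydroxyl is the most acidic and is benzylated first (7); the flanking hydroxyls become MOM ethers (8); the ester becomes the Weinreb amide (9); hydrogenolysis (10) is done before any alkene is present; the free C24 phenol is then O-dichlorovinylated with 11.

**5 from 4, and 4 from 1 and 2.** The C7–C8 bond is cut as an acetylide alkylation, and the C8≡C9 alkyne of 4 is semi-hydrogenated to the Z-alkene of 5. The geometry is thus fixed on a small acyclic fragment, long before the ring is closed.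

## Alternatives that were turned down

**Alternative 1:** (textbook) Disconnection at C8=C9, with the diaryl ether made earlier by an intermolecular Ullmann coupling. The forward key step is ring-closing metathesis of diene A1 at high dilution with a Z-selective catalyst such as [1-(2-adamantyl-κC)-3-(2,6-diisopropylphenyl)imidazolidin-2-ylidene](2-isopropoxybenzylidene)(nitrato)ruthenium. Turned down because:
- The Ullmann coupling needed for A1 joins a phenol flanked by two ortho alkoxy groups to an electron-rich, unactivated aryl halide.
- Ring A must be built separately with two orthogonally protected oxygens.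
- The metathesis has no substrate bias towards Z in an unstrained 22-membered ring, so geometry rests on the catalyst alone.
- The key step forms one unfunctionalised C=C bond and contributes nothing to the arene and ether problem.

**Alternative 2:** Disconnection of the macrocycle at the C19–O bond. The forward key step is an intramolecular copper-mediated etherification of seco-bromophenol A2 (CuI, N,N-dimethylglycine, Cs2CO3, high dilution, above 100 °C). Turned down because:
- The nucleophile is a 2,6-disubstituted phenoxide and the electrophile an aryl bromide with no activating group, so an SNAr path does not exist.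
- Copper-mediated coupling is slow at the dilution a 22-membered ring needs, so oligomerisation and hydrodehalogenation compete.
- An activating nitro group would cost several steps to install and remove.
- Ring A still needs separate oxygen protection.

**Alternative 3:** Biomimetic disconnection of the C24–O bond. The forward key step is constant-current anodic oxidation (carbon anode) of the open-chain bis-resorcinol A3, joining the ring A oxygen to C24. Turned down because:
- A resorcinol radical cation is attacked mainly at carbon ortho or para to its own oxygens, so C–C coupling and attack at C22/C26 compete with the wanted O–C24 bond.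
- The electrode cannot tell the two identical resorcinol rings apart.
- The pyrogallol-type product is oxidised more easily than A3, and the benzylic carbinol is also oxidisable.
- It is the shortest route on paper, but nothing in the substrate controls its selectivity.

Key step: step 14

Remark: 7-chlorohept-1-yne (1) and 3-ethoxycyclobut-2-en-1-one (19) are taken as catalogue chemicals.

## Route

Step 1
Reactants: 1 7-chlorohept-1-yne; 2 1,6-dibromohexane
Product: 4 13-bromo-1-chlorotridec-6-yne, via lithium 7-chlorohept-1-yn-1-ide 3 (not isolated)
Conditions: n-BuLi, THF, −78 °C; then 2 (4 equiv), DMPU, −78 °C to rt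
Reagents that add atoms: none
Why: Acetylide alkylation (SN2): excess dibromide suppresses double alkylation, and the primary chloride reacts far more slowly than bromide, so it is kept as the later Grignard handle.

Step 2
Reactants: 4 13-bromo-1-chlorotridec-6-yne
Product: 5 (6Z)-13-bromo-1-chlorotridec-6-ene
Conditions: H2 (1 atm), Pd/CaCO3 poisoned with Pb(OAc)2 (Lindlar catalyst), quinoline, EtOAc, rt
Reagents that add atoms: none
Why: Lindlar semi-hydrogenation: syn delivery of hydrogen on the poisoned surface sets the (Z) geometry of the future C8=C9 bond, and primary alkyl halides are not hydrogenolysed under these conditions.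

Step 3
Reactants: 6 methyl 3,4,5-trihydroxybenzoate (methyl gallate)
Product: 7 methyl 4-(benzyloxy)-3,5-dihydroxybenzoate
Conditions: BnBr (1.05 equiv), KHCO3, DMF, rt
Reagents that add atoms: benzyl bromide, BrCc1ccccc1
Why: Williamson etherification under a weak base: only the central hydroxyl, para to the ester and the most acidic, is deprotonated by hydrogen carbonate, so alkylation should be selective for that oxygen.

Step 4
Reactants: 7 methyl 4-(benzyloxy)-3,5-dihydroxybenzoate
Product: 8 methyl 4-(benzyloxy)-3,5-bis(methoxymethoxy)benzoate
Conditions: MOMCl, iPr2NEt, CH2Cl2, 0 °C to rt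
Reagents that add atoms: chloromethyl methyl ether, COCCl
Why: Standard acetal protection of the two flanking phenols; MOM ethers tolerate the later organolithium, Grignard and thermal steps and can be removed without protic acid or hydrogen.

Step 5
Reactants: 8 methyl 4-(benzyloxy)-3,5-bis(methoxymethoxy)benzoate
Product: 9 4-(benzyloxy)-N-methoxy-3,5-bis(methoxymethoxy)-N-methylbenzamide
Conditions: MeNH(OMe)·HCl, iPrMgCl, THF, −20 to 0 °C
Reagents that add atoms: N,O-dimethylhydroxylamine hydrochloride, CNOC.Cl
Why: Weinreb amide formation by aminolysis of the ester with the chloromagnesium amide generated in the flask; nothing else in 8 reacts with this reagent.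

Step 6
Reactants: 9 4-(benzyloxy)-N-methoxy-3,5-bis(methoxymethoxy)-N-methylbenzamide
Product: 10 4-hydroxy-N-methoxy-3,5-bis(methoxymethoxy)-N-methylbenzamide
Conditions: H2 (1 atm), 10% Pd/C, EtOAc, rt
Reagents that add atoms: none
Why: Hydrogenolysis of the benzyl ether frees the C24 phenol; it is placed before any alkene or vinyl chloride is present, and the MOM ethers and the amide N–O bond are stable under neutral conditions.

Step 7
Reactants: 10 4-hydroxy-N-methoxy-3,5-bis(methoxymethoxy)-N-methylbenzamide; 11 trichloroethylene
Product: 12 4-{[(E)-1,2-dichloroethenyl]oxy}-N-methoxy-3,5-bis(methoxymethoxy)-N-methylbenzamide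
Conditions: 11 (3 equiv), K2CO3, DMF, 70 °C
Reagents that add atoms: none
Why: Base-mediated O-dichlorovinylation: 11 loses HCl to dichloroacetylene and the phenoxide adds anti; the electrophile is small and linear, so the two ortho MOM ethers should not block it, and the (E)-dichlorovinyl ether is a robust masked ynol ether.

Step 8
Reactants: 12 4-{[(E)-1,2-dichloroethenyl]oxy}-N-methoxy-3,5-bis(methoxymethoxy)-N-methylbenzamide; 5 (6Z)-13-bromo-1-chlorotridec-6-ene
Product: 14 (8Z)-14-chloro-1-[4-{[(E)-1,2-dichloroethenyl]oxy}-3,5-bis(methoxymethoxy)phenyl]tetradec-8-en-1-one, via [(7Z)-13-chlorotridec-7-en-1-yl]magnesium bromide 13 (not isolated)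
Conditions: 5, Mg, THF, 30 °C; then 12, THF, −20 to 0 °C; aq. NH4Cl
Reagents that add atoms: none
Why: Magnesium inserts into C–Br in preference to C–Cl, and the Weinreb ketone synthesis stops at the chelated tetrahedral intermediate; at −20 °C acyl addition should outrun deprotonation of the dichlorovinyl C–H.

Step 9
Reactants: 14 (8Z)-14-chloro-1-[4-{[(E)-1,2-dichloroethenyl]oxy}-3,5-bis(methoxymethoxy)phenyl]tetradec-8-en-1-one
Product: 15 (1R,8Z)-14-chloro-1-[4-{[(E)-1,2-dichloroethenyl]oxy}-3,5-bis(methoxymethoxy)phenyl]tetradec-8-en-1-ol
Conditions: RuCl[(R,R)-TsDPEN](p-cymene) (1 mol%), HCO2H/Et3N (5:2), EtOAc, 35 °C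
Reagents that add atoms: none
Why: Noyori-type asymmetric transfer hydrogenation: the CH/π contact between the aryl group and the arene ligand of the (R,R) catalyst directs hydride to the face that gives the (R)-carbinol, as for acetophenone-type ketones (aryl outranks the n-alkyl chain in both the model and the CIP order); C=C bonds and the alkyl chloride are not reduced.

Step 10
Reactants: 15 (1R,8Z)-14-chloro-1-[4-{[(E)-1,2-dichloroethenyl]oxy}-3,5-bis(methoxymethoxy)phenyl]tetradec-8-en-1-ol
Product: 16 5-[(1R,8Z)-14-chloro-1-(methoxymethoxy)tetradec-8-en-1-yl]-2-{[(E)-1,2-dichloroethenyl]oxy}-1,3-bis(methoxymethoxy)benzene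
Conditions: MOMCl, iPr2NEt, Bu4NI (cat.), CH2Cl2, 0 to 40 °C
Reagents that add atoms: chloromethyl methyl ether, COCCl
Why: O-alkylation leaves the C1–O bond intact, so the (R) configuration is retained; the ether shields the carbinol from the organometallic steps and from the ketene of the key step.

Step 11
Reactants: 16 5-[(1R,8Z)-14-chloro-1-(methoxymethoxy)tetradec-8-en-1-yl]-2-{[(E)-1,2-dichloroethenyl]oxy}-1,3-bis(methoxymethoxy)benzene
Product: 18 ({4-[(1R,8Z)-14-chloro-1-(methoxymethoxy)tetradec-8-en-1-yl]-2,6-bis(methoxymethoxy)phenoxy}ethynyl)trimethylsilane, via lithium alkynyl ether 17 (not isolated)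
Conditions: n-BuLi (2.2 equiv), THF, −78 to −40 °C; then TMSCl, −78 to 0 °C
Reagents that add atoms: chlorotrimethylsilane, C[Si](C)(C)Cl
Why: Dehydrochlorination followed by chlorine–lithium exchange converts the dichlorovinyl ether into the lithium alkynyl ether, and C-silylation masks the alkyne C–H for the Grignard step; below −40 °C the primary chloride, the MOM ethers and C1–H should be untouched.

Step 12
Reactants: 18 ({4-[(1R,8Z)-14-chloro-1-(methoxymethoxy)tetradec-8-en-1-yl]-2,6-bis(methoxymethoxy)phenoxy}ethynyl)trimethylsilane; 19 3-ethoxycyclobut-2-en-1-one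
Product: 22 3-[(6Z,14R)-14-{3,5-bis(methoxymethoxy)-4-[(trimethylsilyl)ethynyloxy]phenyl}-14-(methoxymethoxy)tetradec-6-en-1-yl]cyclobut-2-en-1-one, via alkylmagnesium chloride 20 (not isolated), via 3-ethoxycyclobutenol adduct 21 (not isolated)
Conditions: Mg (I2-activated), THF, 60 °C; then 19, −78 to −20 °C; aq. NH4Cl; then oxalic acid (cat.), CH2Cl2/H2O, 0 °C
Reagents that add atoms: water, O
Why: 1,2-Addition of the Grignard reagent to the vinylogous ester and acid-induced collapse with carbonyl transposition (Stork–Danheiser type) gives the 3-alkylcyclobutenone, whose carbonyl oxygen comes from water; the silylated ynol ether has no acidic hydrogen, and catalytic oxalic acid should be too weak to hydrate it or to cleave MOM ethers.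

Step 13
Reactants: 22 3-[(6Z,14R)-14-{3,5-bis(methoxymethoxy)-4-[(trimethylsilyl)ethynyloxy]phenyl}-14-(methoxymethoxy)tetradec-6-en-1-yl]cyclobut-2-en-1-one
Product: 23 3-[(6Z,14R)-14-[4-(ethynyloxy)-3,5-bis(methoxymethoxy)phenyl]-14-(methoxymethoxy)tetradec-6-en-1-yl]cyclobut-2-en-1-one
Conditions: TBAF, AcOH, THF, 0 °C
Reagents that add atoms: none
Why: Fluoride-induced protodesilylation of the alkynylsilane; buffering with acetic acid keeps the medium non-basic so that the electrophilic cyclobutenone and the ynol ether should survive, and MOM ethers are inert to fluoride.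

Step 14
Reactants: 23 3-[(6Z,14R)-14-[4-(ethynyloxy)-3,5-bis(methoxymethoxy)phenyl]-14-(methoxymethoxy)tetradec-6-en-1-yl]cyclobut-2-en-1-one
Product: 28 (R,Z)-configured macrocyclic C17-phenol bearing MOM ethers on the C1 oxygen and on both ring B oxygens, via vinylketene 24 (not isolated), via vinylcyclobutenone 25 (not isolated), via dienylketene 26 (not isolated), via cyclohexadienone 27 (not isolated)
Conditions: toluene (degassed), 100 °C, syringe-pump addition of 23 over 16 h (final 0.5 mM), then 110 °C, 3 h
Reagents that add atoms: none
Why: Proposed new method: at 100 °C the cyclobutenone of 23 opens reversibly (4π electrocyclic) to vinylketene 24, whose ketene C=C adds in a [2+2] cycloaddition to the tethered aryloxyalkyne (ketene carbon to the terminal CH, which becomes C18; α-carbon, which becomes C20, to the oxygen-bearing alkyne carbon C19) to give 25, and 4π opening of 25 to dienylketene 26, 6π electrocyclisation to dienone 27 and tautomerisation give phenol 28. The closest known reaction type is the intermolecular Danheiser benzannulation of 3-substituted cyclobutenones with alkoxy- and siloxyalkynes, which delivers 5-substituted resorcinol monoethers with this regiochemistry; what is new is the tether, which turns the [2+2] event into a macrocyclisation. The 22-membered ring is closed in the [2+2] step by the C19–C20 bond (an unstrained large-ring closure with both reacting π systems inside the ring), and ring A is closed afterwards by the 6π electrocyclisation that forms C16–C17. No stereocenter remains from the step: the sp3 carbon of 25 is erased on aromatisation, and C1 is remote and configurationally inert under neutral thermolysis. The regiochemistry is fixed by polarity: the nucleophilic β-carbon of the ynol ether attacks the ketene carbon, so the ketene oxygen becomes the free C17 hydroxyl, the ether oxygen sits at C19 and the chain at C15. The selectivity needed is ring closure over bimolecular capture; it should be secured by the reversible formation of 24 (present only in trace concentration and returning to 23 when not trapped, so ketene dimerisation is negligible) and by slow addition to 0.5 mM. Chemoselectivity for the ynol ether over the C8=C9 alkene follows from the much higher ketenophilicity of the oxygen-substituted alkyne, whose oxygen lone pair is left to the triple bond because the 2,6-dioxygenated ring B is twisted out of conjugation; an aryl ynol ether has no β-hydrogen and cannot fragment by a retro-ene path.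

Step 15
Reactants: 28 (R,Z)-configured macrocyclic C17-phenol bearing MOM ethers on the C1 oxygen and on both ring B oxygens
Product: 30 target macrocycle CNP0316989.2, via silylated bipyridinium triflate 29 (not isolated)
Conditions: TMSOTf, 2,2'-bipyridyl, CH2Cl2, 0 °C to rt; then H2O, rt
Reagents that add atoms: none
Why: Non-protic MOM cleavage: the aryl MOM ethers are converted into aryl silyl ethers and the alkyl MOM ether into an N-(alkoxymethyl)bipyridinium salt, all hydrolysed by water; only acetal C–O bonds are broken, so the C1–O bond, the (R) configuration and the Z-alkene should stay untouched.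

## Compound list

1 | 7-chlorohept-1-yne | C#CCCCCCCl | starting material
2 | 1,6-dibromohexane | BrCCCCCCBr | starting material
3 | lithium 7-chlorohept-1-yn-1-ide (formed in the flask) | [Li]C#CCCCCCCl | intermediate
4 | 13-bromo-1-chlorotridec-6-yne | ClCCCCCC#CCCCCCCBr | intermediate
5 | (6Z)-13-bromo-1-chlorotridec-6-ene | ClCCCCC/C=C\CCCCCCBr | intermediate
6 | methyl 3,4,5-trihydroxybenzoate (methyl gallate) | COC(=O)c1cc(O)c(O)c(O)c1 | starting material
7 | methyl 4-(benzyloxy)-3,5-dihydroxybenzoate | COC(=O)c1cc(O)c(OCc2ccccc2)c(O)c1 | intermediate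
8 | methyl 4-(benzyloxy)-3,5-bis(methoxymethoxy)benzoate | COC(=O)c1cc(OCOC)c(OCc2ccccc2)c(OCOC)c1 | intermediate
9 | 4-(benzyloxy)-N-methoxy-3,5-bis(methoxymethoxy)-N-methylbenzamide | CON(C)C(=O)c1cc(OCOC)c(OCc2ccccc2)c(OCOC)c1 | intermediate
10 | 4-hydroxy-N-methoxy-3,5-bis(methoxymethoxy)-N-methylbenzamide | CON(C)C(=O)c1cc(OCOC)c(O)c(OCOC)c1 | intermediate
11 | trichloroethylene (1,1,2-trichloroethene) | ClC=C(Cl)Cl | starting material
12 | 4-{[(E)-1,2-dichloroethenyl]oxy}-N-methoxy-3,5-bis(methoxymethoxy)-N-methylbenzamide | CON(C)C(=O)c1cc(OCOC)c(O/C(Cl)=C\Cl)c(OCOC)c1 | intermediate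
13 | [(7Z)-13-chlorotridec-7-en-1-yl]magnesium bromide (formed in the flask) | ClCCCCC/C=C\CCCCCC[Mg]Br | intermediate
14 | (8Z)-14-chloro-1-[4-{[(E)-1,2-dichloroethenyl]oxy}-3,5-bis(methoxymethoxy)phenyl]tetradec-8-en-1-one | ClCCCCC/C=C\CCCCCCC(=O)c1cc(OCOC)c(O/C(Cl)=C\Cl)c(OCOC)c1 | intermediate
15 | (1R,8Z)-14-chloro-1-[4-{[(E)-1,2-dichloroethenyl]oxy}-3,5-bis(methoxymethoxy)phenyl]tetradec-8-en-1-ol | COCOc1cc(cc(OCOC)c1O/C(Cl)=C\Cl)[C@H](O)CCCCCC/C=C\CCCCCCl | intermediate
16 | 5-[(1R,8Z)-14-chloro-1-(methoxymethoxy)tetradec-8-en-1-yl]-2-{[(E)-1,2-dichloroethenyl]oxy}-1,3-bis(methoxymethoxy)benzene | COCOc1cc(cc(OCOC)c1O/C(Cl)=C\Cl)[C@H](OCOC)CCCCCC/C=C\CCCCCCl | intermediate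
17 | lithium 2-{4-[(1R,8Z)-14-chloro-1-(methoxymethoxy)tetradec-8-en-1-yl]-2,6-bis(methoxymethoxy)phenoxy}ethyn-1-ide (formed in the flask) | COCOc1cc(cc(OCOC)c1OC#C[Li])[C@H](OCOC)CCCCCC/C=C\CCCCCCl | intermediate
18 | ({4-[(1R,8Z)-14-chloro-1-(methoxymethoxy)tetradec-8-en-1-yl]-2,6-bis(methoxymethoxy)phenoxy}ethynyl)trimethylsilane | COCOc1cc(cc(OCOC)c1OC#C[Si](C)(C)C)[C@H](OCOC)CCCCCC/C=C\CCCCCCl | intermediate
19 | 3-ethoxycyclobut-2-en-1-one | CCOC1=CC(=O)C1 | starting material
20 | [(6Z,14R)-14-{3,5-bis(methoxymethoxy)-4-[(trimethylsilyl)ethynyloxy]phenyl}-14-(methoxymethoxy)tetradec-6-en-1-yl]magnesium chloride (formed in the flask) | COCOc1cc(cc(OCOC)c1OC#C[Si](C)(C)C)[C@H](OCOC)CCCCCC/C=C\CCCCC[Mg]Cl | intermediate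
21 | 3-ethoxy-1-[(6Z,14R)-14-{3,5-bis(methoxymethoxy)-4-[(trimethylsilyl)ethynyloxy]phenyl}-14-(methoxymethoxy)tetradec-6-en-1-yl]cyclobut-2-en-1-ol, both epimers at the ring carbinol carbon (crude, not purified) | COCOc1cc(cc(OCOC)c1OC#C[Si](C)(C)C)[C@H](OCOC)CCCCCC/C=C\CCCCCC2(O)C=C(OCC)C2 | intermediate
22 | 3-[(6Z,14R)-14-{3,5-bis(methoxymethoxy)-4-[(trimethylsilyl)ethynyloxy]phenyl}-14-(methoxymethoxy)tetradec-6-en-1-yl]cyclobut-2-en-1-one | COCOc1cc(cc(OCOC)c1OC#C[Si](C)(C)C)[C@H](OCOC)CCCCCC/C=C\CCCCCC2=CC(=O)C2 | intermediate
23 | 3-[(6Z,14R)-14-[4-(ethynyloxy)-3,5-bis(methoxymethoxy)phenyl]-14-(methoxymethoxy)tetradec-6-en-1-yl]cyclobut-2-en-1-one | COCOc1cc(cc(OCOC)c1OC#C)[C@H](OCOC)CCCCCC/C=C\CCCCCC2=CC(=O)C2 | intermediate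
24 | (9Z,17R)-17-[4-(ethynyloxy)-3,5-bis(methoxymethoxy)phenyl]-17-(methoxymethoxy)-3-methylideneheptadeca-1,9-dien-1-one (vinylketene, formed in the flask) | COCOc1cc(cc(OCOC)c1OC#C)[C@H](OCOC)CCCCCC/C=C\CCCCCC(=C)C=C=O | intermediate
25 | macrocyclic 3-aryloxy-4-alkenylcyclobut-2-en-1-one: four-membered ring C17(=O)–C18H=C19(O–C24)–C20H, with C20 carrying the C15(=C16H2)–C14 unit; 22-membered ring closed; both epimers at C20 (formed in the flask) | COCOc1cc(cc(OCOC)c1OC3=CC(=O)C3C(=C)CCCCC/C=C\CCCCCC2)[C@@H]2OCOC | intermediate
26 | macrocyclic dienylketene O=C17=C18H–C19(O–C24)=C20H–C15(=C16H2)–C14, ketene and methylidene groups cis across C19=C20 (formed in the flask) | COCOc1cc(cc(OCOC)c1OC(/C=C=O)=C/C(=C)CCCCC/C=C\CCCCCC2)[C@@H]2OCOC | intermediate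
27 | macrocyclic 3-aryloxy-5-alkylcyclohexa-2,4-dien-1-one, keto tautomer of 28 (formed in the flask) | COCOc1cc(cc(OCOC)c1OC3=CC(=O)CC(=C3)CCCCC/C=C\CCCCCC2)[C@@H]2OCOC | intermediate
28 | (R,Z)-configured 22-membered macrocycle: ring A with free C17–OH, the C19–O–C24 ether and the C15–C14 bond; ring B with MOM ethers on the oxygens of C23 and C25; C1–OMOM; (8Z)-alkene | COCOc1cc(cc(OCOC)c1Oc3cc(O)cc(c3)CCCCC/C=C\CCCCCC2)[C@@H]2OCOC | intermediate
29 | macrocycle with trimethylsilyl ethers on the oxygens of C17, C23 and C25 and a 1-(alkoxymethyl)-2,2'-bipyridin-1-ium group on the C1 oxygen, as the triflate (formed in the flask) | C[Si](C)(C)Oc1cc(cc(O[Si](C)(C)C)c1Oc3cc(O[Si](C)(C)C)cc(c3)CCCCC/C=C\CCCCCC2)[C@@H]2OC[n+]4ccccc4-c5ccccn5.[O-]S(=O)(=O)C(F)(F)F | intermediate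
30 | target CNP0316989.2: (R,Z)-configured 22-membered macrocycle; ring A with C17–OH, the C19–O–C24 ether and the C15–C14 bond; ring B with C23–OH and C25–OH; (1R)-C1–OH; (8Z)-alkene | Oc1cc2cc(c1)Oc1c(O)cc(cc1O)[C@H](O)CCCCCC/C=C\CCCCC2 | target

## Step count and least certain steps

Total: 15 steps. Longest linear sequence: 13 steps (steps 3–15 from methyl gallate 6). The chain branch (steps 1–2) joins at step 8.

**Step 14 (key step, proposed new method).** The most likely failure is bimolecular capture of the vinylketene by the ynol ether of a second molecule, because a 22-membered ring has a low effective molarity; thermal loss of the ynol ether during the long addition is the second risk. The fallback uses known chemistry, sets out from 12 and returns at 28: the benzannulation is run intermolecularly and the macrocycle is closed at C8=C9 instead. Oct-7-en-1-ylmagnesium bromide F1 (from commercial 8-bromooct-1-ene and Mg) adds to 12 to give ketone F2. Transfer hydrogenation as in step 9 gives (R)-alcohol F3, MOMCl/iPr2NEt gives MOM ether F4, and n-BuLi followed by methanol gives terminal ynol ether F5. Separately, hept-6-en-1-ylmagnesium bromide F6 (from commercial 7-bromohept-1-ene and Mg) adds to 19 and acid collapse gives cyclobutenone F7. Heating F5 with F7 in toluene (0.5 M, 80–110 °C), the standard intermolecular Danheiser benzannulation, should give diene phenol F8. Z-selective ring-closing metathesis of F8 with [1-(2-adamantyl-κC)-3-(2,6-diisopropylphenyl)imidazolidin-2-ylidene](2-isopropoxybenzylidene)(nitrato)ruthenium at 2 mM then closes the ring to 28.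

**Step 12.** The most likely failure is slow or incomplete magnesium insertion into the unactivated C–Cl bond at 60 °C, accompanied by Wurtz coupling or by attack of the organomagnesium on the silylated ynol ether of a second molecule; hydration of the ynol ether or loss of MOM during the acid collapse is the second risk. The fallback sets out from 18 and returns at 22: halide exchange (NaI, acetone, reflux) gives iodide F9. Iodine–lithium exchange (t-BuLi, 2.1 equiv, Et2O/pentane, −78 °C), addition of 19 and collapse of the alkoxide with (CF3CO)2O followed by aq. NaHCO3 then give 22 without heating and without aqueous acid.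

**Step 13.** The most likely failure is attack of fluoride or acetate on the strained enone (ring opening or conjugate addition) or partial loss of the ynol ether. The fallback sets out from 22 and returns at 28: the desilylation is omitted and the silicon is carried through the ring closure. Heating 22 under the conditions of step 14 should give 2-(trimethylsilyl)phenol macrocycle F10 (silicon at C18), and ipso-protodesilylation with TBAF in wet THF returns to 28.

**Step 9.** The most likely failure is incomplete enantioselectivity, because aryl/n-alkyl discrimination is lower than aryl/methyl, or slow turnover with the electron-rich ketone. The fallback sets out from 14, returns at 15 and makes no new compound: Corey–Bakshi–Shibata reduction with (S)-2-methyl-CBS-oxazaborolidine and catecholborane in toluene at −78 °C. This Lewis-acid-directed borane reduction has a different stereocontrol model and the same (R) outcome, and catecholborane does not hydroborate the alkenes at that temperature.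

## Further compounds

F1 | step 14 | oct-7-en-1-ylmagnesium bromide | C=CCCCCCC[Mg]Br
F2 | step 14 | 1-[4-{[(E)-1,2-dichloroethenyl]oxy}-3,5-bis(methoxymethoxy)phenyl]non-8-en-1-one | C=CCCCCCCC(=O)c1cc(OCOC)c(O/C(Cl)=C\Cl)c(OCOC)c1
F3 | step 14 | (1R)-1-[4-{[(E)-1,2-dichloroethenyl]oxy}-3,5-bis(methoxymethoxy)phenyl]non-8-en-1-ol | COCOc1cc(cc(OCOC)c1O/C(Cl)=C\Cl)[C@H](O)CCCCCCC=C
F4 | step 14 | 2-{[(E)-1,2-dichloroethenyl]oxy}-1,3-bis(methoxymethoxy)-5-[(1R)-1-(methoxymethoxy)non-8-en-1-yl]benzene | COCOc1cc(cc(OCOC)c1O/C(Cl)=C\Cl)[C@H](OCOC)CCCCCCC=C
F5 | step 14 | 2-(ethynyloxy)-1,3-bis(methoxymethoxy)-5-[(1R)-1-(methoxymethoxy)non-8-en-1-yl]benzene | COCOc1cc(cc(OCOC)c1OC#C)[C@H](OCOC)CCCCCCC=C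
F6 | step 14 | hept-6-en-1-ylmagnesium bromide | C=CCCCCC[Mg]Br
F7 | step 14 | 3-(hept-6-en-1-yl)cyclobut-2-en-1-one | C=CCCCCCC1=CC(=O)C1
F8 | step 14 | 3-(hept-6-en-1-yl)-5-{2,6-bis(methoxymethoxy)-4-[(1R)-1-(methoxymethoxy)non-8-en-1-yl]phenoxy}phenol | C=CCCCCCc1cc(O)cc(Oc2c(OCOC)cc(cc2OCOC)[C@H](OCOC)CCCCCCC=C)c1
F9 | step 12 | ({4-[(1R,8Z)-14-iodo-1-(methoxymethoxy)tetradec-8-en-1-yl]-2,6-bis(methoxymethoxy)phenoxy}ethynyl)trimethylsilane | COCOc1cc(cc(OCOC)c1OC#C[Si](C)(C)C)[C@H](OCOC)CCCCCC/C=C\CCCCCI
F10 | step 13 | macrocycle 28 carrying a trimethylsilyl group at C18 | COCOc1cc(cc(OCOC)c1Oc3c([Si](C)(C)C)c(O)cc(c3)CCCCC/C=C\CCCCCC2)[C@@H]2OCOC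
F0 | step 9 | none | none
A1 | alternative 1 | 5-[(1R)-1-(methoxymethoxy)non-8-en-1-yl]-2-[3-(hept-6-en-1-yl)-5-(methoxymethoxy)phenoxy]-1,3-bis(methoxymethoxy)benzene | C=CCCCCCc1cc(OCOC)cc(Oc2c(OCOC)cc(cc2OCOC)[C@H](OCOC)CCCCCCC=C)c1
A2 | alternative 2 | 4-[(1R,8Z)-14-[3-bromo-5-(methoxymethoxy)phenyl]-1-(methoxymethoxy)tetradec-8-en-1-yl]-2,6-bis(methoxymethoxy)phenol | COCOc1cc(cc(OCOC)c1O)[C@H](OCOC)CCCCCC/C=C\CCCCCc2cc(Br)cc(OCOC)c2
A3 | alternative 3 | (1R,8Z)-1,14-bis(3,5-dihydroxyphenyl)tetradec-8-en-1-ol | Oc1cc(O)cc(c1)CCCCC/C=C\CCCCCC[C@@H](O)c1cc(O)cc(O)c1
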